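(The numbers in the tables come from a simulation on assumed constants; the scatter is artificial.)

**Your decision.** Read substrate beside target in every sample, so that you can hold [substrate]/[target] against the odds reckoned below.

| flask | substrate | capture agent | remark | time |
|---|---|---|---|---|
| larch | 0.063 M | 0.63 mM | run made earlier |  |
| maple | 0.063 M | 0.95 mM | run made earlier |  |
| ash | 0.032 M | 1.26 mM | run made earlier |  |
| flask | 0.063 M | 1.26 mM |  | 12 h |

| run | time / h | target / % | substrate / % |
|---|---|---|---|
| larch | 0.333 | 21 | 72 |
| larch | 0.667 | 35 | 53 |
| larch | 1.33 | 48 | 26 |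
| larch | 3.00 | 37 | 4 |
| larch | 6.00 | 11 | 0 |
| larch | 12.0 | 2 | 0 |
| maple | 0.333 | 18 | 71 |
| maple | 0.667 | 37 | 50 |
| maple | 1.33 | 50 | 28 |
| maple | 3.00 | 38 | 4 |
| maple | 6.00 | 10 | 0 |
| maple | 12.0 | 1 | 1 |
| ash | 0.333 | 21 | 76 |
| ash | 0.833 | 41 | 45 |
| ash | 2.00 | 46 | 13 |
| ash | 5.00 | 16 | 3 |
| ash | 12.0 | 0 | 0 |

(scatter of a reading: 1.5 percentage points)



* time up to 12 h at which target stands highest
* the amount of target, in percent of the substrate charged, at that time

**The start.** Follow one molecule. As substrate it leaves at a steady chance per hour: larch and maple pooled from 0.333 h to 1.33 h give 0.977 h⁻¹, and ash, with half the substrate, gives 1.06 h⁻¹. So the rise of target starts at about that rate, taken on the charge.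

**The slowing.** Two things slow that rise. Making shrinks with substrate, to 27.0% of its start by 1.33 h, and using grows with target. From 3.00 h to 6.00 h, pooled target falls at 0.424 h⁻¹. Substrate was still feeding it, so the loss is larger by a factor 1.15, which gives 0.487 h⁻¹.

**The odds.** The selectivity factor 2.00 is how much likelier a substrate molecule is to move on in a given moment than a target molecule. Making over using is r[substrate]/[target], and target crests when this reaches one. In a two-step picture, ln r over the difference of the two rates gives my crest at 1.42 h, with a height of 50.0%.

**The forecast.** It says 1.5 h and 49%, later and lower than my reckoning, and of this flask it says “I expect the same behaviour”.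

**The flask.** The flask peaks at 48.9% at 1.47 h. At 0.715 h, target in the flask is still made 2.61 times faster than it is used up. At the best time the flask holds 24.1% substrate and 48.9% target, so r[substrate]/[target] stands at 0.986.

    substrate ⇌ open intermediate (K = 2.10, k = 1.00 h⁻¹)
    open intermediate → target (k = 15.0 h⁻¹)
    target → over-reaction product (k = 0.510 h⁻¹)
    open intermediate + capture agent → trapped intermediate (k = 10.0 M⁻¹ h⁻¹)

**A later reading.** Read the same flask at 8.0 h: my two rates, through r, give 4.06% target. The computed flask holds 3.60% target and 0.0435% substrate.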